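**Retrosynthetic overview**
- The two aryl–prenyl C–C bonds are made together, late, by a twofold aromatic Claisen rearrangement ([3,3]) of a bis(1,1-dimethylallyl) aryl ether; one desilylation then gives the target.
- The butenolide is closed from a tertiary α-ketol by O-acylation with acetoxyacetyl chloride and intramolecular aldol condensation.
- The α-ketol comes from an aldol reaction between a catechol-derived aldehyde (ring B) and the lithium enolate of a cis-2-tert-butyl-1,3-dioxolan-4-one (ring A part), followed by methanolysis and oxidation.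
- The dioxolanone comes from (S)-4-hydroxyphenyllactic acid, made from L-tyrosine; the tyrosine centre is relayed through the acetal carbon and becomes the quaternary (R)-centre.
- Ring order: temporary dioxolanone first, butenolide second; both benzene rings are bought.

Assumption: tert-butyl (2-methylbut-3-en-2-yl) carbonate is bought as a catalogue reagent; the target is the (R)-enantiomer that the SMILES encodes.

**Route**

Step 1
Reactants: 1 L-tyrosine
Product: 4 (2S)-2-hydroxy-3-(4-hydroxyphenyl)propanoic acid, via diazonium carboxylate 2 (not isolated), via α-lactone 3 (not isolated)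
Conditions: NaNO2 (1.5 equiv), 1 M aq. H2SO4, 0 → 23 °C
Reagents that add atoms: water, O
Why: Diazotisation of the α-amino acid (deaminative hydroxylation) gives net retention because the carboxylate displaces N2 with inversion to the α-lactone and water opens it with a second inversion, so the bought (S)-centre is kept.

Step 2
Reactants: 4 (2S)-2-hydroxy-3-(4-hydroxyphenyl)propanoic acid
Product: 5 (2S,5S)-2-tert-butyl-5-(4-hydroxybenzyl)-1,3-dioxolan-4-one
Conditions: t-BuCHO (2 equiv), TsOH·H2O (5 mol %), H2SO4 (cat.), pentane, reflux, Dean–Stark trap; recrystallisation to remove the minor trans isomer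
Reagents that add atoms: pivalaldehyde, CC(C)(C)C=O
Why: Acid-catalysed acetalisation under thermodynamic control favours the cis-2,5-disubstituted dioxolanone, so the (S)-centre of 4 sets the new acetal centre as (S) (first half of Seebach's self-regeneration of stereocentres).

Step 3
Reactants: 5 (2S,5S)-2-tert-butyl-5-(4-hydroxybenzyl)-1,3-dioxolan-4-one
Product: 6 (2S,5S)-2-tert-butyl-5-{4-[(2-methylbut-3-en-2-yl)oxy]benzyl}-1,3-dioxolan-4-one
Conditions: tert-butyl (2-methylbut-3-en-2-yl) carbonate (1.3 equiv), Pd(PPh3)4 (2 mol %), THF, 0 → 23 °C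
Reagents that add atoms: tert-butyl (2-methylbut-3-en-2-yl) carbonate, CC(C)(C)OC(=O)OC(C)(C)C=C
Why: Decarboxylative Tsuji–Trost O-allylation, in which the phenoxide formed by the released tert-butoxide attacks the 1,1-dimethylallyl palladium cation at its tertiary terminus to give the branched ether under kinetic control while the dioxolanone is left untouched.

Step 4
Reactants: 7 3,4-dihydroxybenzaldehyde
Product: 8 3-hydroxy-4-[(2-methylbut-3-en-2-yl)oxy]benzaldehyde
Conditions: tert-butyl (2-methylbut-3-en-2-yl) carbonate (1.05 equiv), Pd(PPh3)4 (2 mol %), THF, 0 °C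
Reagents that add atoms: tert-butyl (2-methylbut-3-en-2-yl) carbonate, CC(C)(C)OC(=O)OC(C)(C)C=C
Why: The same decarboxylative Tsuji–Trost etherification, in which the single equivalent of tert-butoxide ionises the more acidic 4-OH (para to the formyl group), so the 4-O-ether forms selectively.

Step 5
Reactants: 8 3-hydroxy-4-[(2-methylbut-3-en-2-yl)oxy]benzaldehyde
Product: 9 4-[(2-methylbut-3-en-2-yl)oxy]-3-[(triisopropylsilyl)oxy]benzaldehyde
Conditions: i-Pr3SiCl (1.3 equiv), imidazole (2.5 equiv), DMAP (cat.), DMF, 23 °C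
Reagents that add atoms: chlorotriisopropylsilane, CC(C)[Si](Cl)(C(C)C)C(C)C
Why: Standard silylation of the remaining phenol gives a bulky aryl silyl ether that withstands the enolate, methoxide and DBU steps ahead and cannot take part in the later rearrangement.

Step 6
Reactants: 6 (2S,5S)-2-tert-butyl-5-{4-[(2-methylbut-3-en-2-yl)oxy]benzyl}-1,3-dioxolan-4-one; 9 4-[(2-methylbut-3-en-2-yl)oxy]-3-[(triisopropylsilyl)oxy]benzaldehyde
Product: 11 (2S,5R)-2-tert-butyl-5-[(RS)-hydroxy{4-[(2-methylbut-3-en-2-yl)oxy]-3-[(triisopropylsilyl)oxy]phenyl}methyl]-5-{4-[(2-methylbut-3-en-2-yl)oxy]benzyl}-1,3-dioxolan-4-one, via lithium enolate 10 (not isolated)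
Conditions: LiN(i-Pr)2 (1.1 equiv), THF, −78 °C, 30 min; then 9 (1.2 equiv), −78 °C, 1 h; AcOH, −78 °C
Reagents that add atoms: none
Why: Aldol addition of the Seebach dioxolanone enolate, in which the aldehyde approaches anti to the tert-butyl group so the new C–C bond replaces the former α-H and the quaternary centre is set as (5R) by the acetal centre that L-tyrosine installed (the carbinol centre is a mixture and is erased in step 8).

Step 7
Reactants: 11 (2S,5R)-aldol adduct
Product: 12 methyl (2R,3RS)-2,3-dihydroxy-2-{4-[(2-methylbut-3-en-2-yl)oxy]benzyl}-3-{4-[(2-methylbut-3-en-2-yl)oxy]-3-[(triisopropylsilyl)oxy]phenyl}propanoate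
Conditions: NaOMe (0.2 equiv), MeOH/THF 3:1, 0 °C; then AcOH
Reagents that add atoms: methanol, CO
Why: Methoxide-catalysed transesterification of the acetal-bound lactone carbonyl releases a hemiacetal that collapses to pivalaldehyde and the tertiary alcohol, which removes the relay centre without touching the quaternary centre, and cold catalytic base spares the aryl silyl ether and avoids retro-aldol cleavage.

Step 8
Reactants: 12 methyl (2R,3RS)-2,3-dihydroxy ester
Product: 13 methyl (2R)-2-hydroxy-2-{4-[(2-methylbut-3-en-2-yl)oxy]benzyl}-3-{4-[(2-methylbut-3-en-2-yl)oxy]-3-[(triisopropylsilyl)oxy]phenyl}-3-oxopropanoate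
Conditions: IBX (1.5 equiv), DMSO, 23 °C
Reagents that add atoms: none
Why: 2-Iodoxybenzoic acid oxidises the secondary benzylic alcohol of the 1,2-diol to the aryl ketone without glycol cleavage and leaves the tertiary alcohol alone, which merges both carbinol epimers into one α-ketol.

Step 9
Reactants: 13 methyl (2R)-α-ketol
Product: 16 methyl (2R)-4-hydroxy-2-{4-[(2-methylbut-3-en-2-yl)oxy]benzyl}-3-{4-[(2-methylbut-3-en-2-yl)oxy]-3-[(triisopropylsilyl)oxy]phenyl}-5-oxo-2,5-dihydrofuran-2-carboxylate, via acetoxyacetate ester 14 (not isolated), via enol acetate 15 (not isolated)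
Conditions: AcOCH2COCl (1.5 equiv), pyridine (3 equiv), DMAP (0.2 equiv), CH2Cl2, 0 → 23 °C; then DBU (4 equiv), MeCN, 23 °C; then MeOH, 0 °C; aq. citric acid work-up
Reagents that add atoms: acetoxyacetyl chloride, CC(=O)OCC(=O)Cl
Why: O-Acylation of the tertiary α-ketol followed by DBU-mediated intramolecular aldol condensation (5-exo attack of the acetoxyacetate enolate on the aryl ketone, then dehydration) closes the butenolide, and DBU/methanol transesterifies the activated enol acetate to the free enol, while the quaternary centre has no acidic hydrogen and is unaffected.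

Step 10
Reactants: 16 methyl (2R)-4-hydroxybutenolide bis(1,1-dimethylallyl) ether
Product: 18 methyl (2R)-4-hydroxy-2-[4-hydroxy-3-(3-methylbut-2-en-1-yl)benzyl]-3-{4-hydroxy-3-(3-methylbut-2-en-1-yl)-5-[(triisopropylsilyl)oxy]phenyl}-5-oxo-2,5-dihydrofuran-2-carboxylate, via bis-dienone 17 (not isolated)
Conditions: degassed PhNEt2, 140 °C, Ar, 2 h
Reagents that add atoms: none
Why: Twofold aromatic Claisen rearrangement ([3,3]-sigmatropic shift) of the two aryl 1,1-dimethylallyl ethers forms both aryl–prenyl bonds with allylic transposition; on ring A the two ortho positions are equivalent, on ring B only C-5 is free, and both para positions are blocked, so tautomerisation of the ortho-dienones gives the two ortho-prenylphenols and the remote quaternary centre is untouched.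

Step 11
Reactants: 18 methyl (2R)-bis-prenylated silyl ether
Product: 19 methyl (2R)-3-[3,4-dihydroxy-5-(3-methylbut-2-en-1-yl)phenyl]-4-hydroxy-2-[4-hydroxy-3-(3-methylbut-2-en-1-yl)benzyl]-5-oxo-2,5-dihydrofuran-2-carboxylate
Conditions: Bu4NF (1.2 equiv), AcOH (1.5 equiv), THF, 0 °C
Reagents that add atoms: none
Why: Fluoride-mediated desilylation of the aryl silyl ether under acetic acid buffering frees the catechol without opening the lactone, hydrolysing the methyl ester or cyclising the ortho-prenylphenols, and leaves the (R)-centre as set.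

**Compound list**

1 | L-tyrosine | N[C@@H](Cc1ccc(O)cc1)C(=O)O | starting material
2 | (S)-1-carboxylato-2-(4-hydroxyphenyl)ethanediazonium | N#[N+][C@@H](Cc1ccc(O)cc1)C([O-])=O | intermediate (not isolated)
3 | (R)-3-(4-hydroxybenzyl)oxiran-2-one | O=C1O[C@@H]1Cc1ccc(O)cc1 | intermediate (not isolated)
4 | (2S)-2-hydroxy-3-(4-hydroxyphenyl)propanoic acid | O[C@@H](Cc1ccc(O)cc1)C(=O)O | intermediate
5 | (2S,5S)-2-tert-butyl-5-(4-hydroxybenzyl)-1,3-dioxolan-4-one | O=C1O[C@@H](C(C)(C)C)O[C@H]1Cc1ccc(O)cc1 | intermediate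
6 | (2S,5S)-2-tert-butyl-5-{4-[(2-methylbut-3-en-2-yl)oxy]benzyl}-1,3-dioxolan-4-one | O=C1O[C@@H](C(C)(C)C)O[C@H]1Cc1ccc(OC(C)(C)C=C)cc1 | intermediate
7 | 3,4-dihydroxybenzaldehyde | O=Cc1ccc(O)c(O)c1 | starting material
8 | 3-hydroxy-4-[(2-methylbut-3-en-2-yl)oxy]benzaldehyde | O=Cc1ccc(OC(C)(C)C=C)c(O)c1 | intermediate
9 | 4-[(2-methylbut-3-en-2-yl)oxy]-3-[(triisopropylsilyl)oxy]benzaldehyde | O=Cc1ccc(OC(C)(C)C=C)c(O[Si](C(C)C)(C(C)C)C(C)C)c1 | intermediate
10 | lithium (2S)-2-tert-butyl-5-{4-[(2-methylbut-3-en-2-yl)oxy]benzyl}-1,3-dioxol-4-olate | [Li+].[O-]C1=C(Cc2ccc(OC(C)(C)C=C)cc2)O[C@H](C(C)(C)C)O1 | intermediate (not isolated)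
11 | (2S,5R)-2-tert-butyl-5-[(RS)-hydroxy{4-[(2-methylbut-3-en-2-yl)oxy]-3-[(triisopropylsilyl)oxy]phenyl}methyl]-5-{4-[(2-methylbut-3-en-2-yl)oxy]benzyl}-1,3-dioxolan-4-one | O=C1O[C@@H](C(C)(C)C)O[C@]1(Cc2ccc(OC(C)(C)C=C)cc2)C(O)c3ccc(OC(C)(C)C=C)c(O[Si](C(C)C)(C(C)C)C(C)C)c3 | intermediate
12 | methyl (2R,3RS)-2,3-dihydroxy-2-{4-[(2-methylbut-3-en-2-yl)oxy]benzyl}-3-{4-[(2-methylbut-3-en-2-yl)oxy]-3-[(triisopropylsilyl)oxy]phenyl}propanoate | COC(=O)[C@@](O)(Cc1ccc(OC(C)(C)C=C)cc1)C(O)c1ccc(OC(C)(C)C=C)c(O[Si](C(C)C)(C(C)C)C(C)C)c1 | intermediate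
13 | methyl (2R)-2-hydroxy-2-{4-[(2-methylbut-3-en-2-yl)oxy]benzyl}-3-{4-[(2-methylbut-3-en-2-yl)oxy]-3-[(triisopropylsilyl)oxy]phenyl}-3-oxopropanoate | COC(=O)[C@@](O)(Cc1ccc(OC(C)(C)C=C)cc1)C(=O)c1ccc(OC(C)(C)C=C)c(O[Si](C(C)C)(C(C)C)C(C)C)c1 | intermediate
14 | methyl (2R)-2-[(acetoxyacetyl)oxy]-2-{4-[(2-methylbut-3-en-2-yl)oxy]benzyl}-3-{4-[(2-methylbut-3-en-2-yl)oxy]-3-[(triisopropylsilyl)oxy]phenyl}-3-oxopropanoate | COC(=O)[C@@](OC(=O)COC(C)=O)(Cc1ccc(OC(C)(C)C=C)cc1)C(=O)c1ccc(OC(C)(C)C=C)c(O[Si](C(C)C)(C(C)C)C(C)C)c1 | intermediate (not isolated)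
15 | methyl (2R)-4-acetoxy-2-{4-[(2-methylbut-3-en-2-yl)oxy]benzyl}-3-{4-[(2-methylbut-3-en-2-yl)oxy]-3-[(triisopropylsilyl)oxy]phenyl}-5-oxo-2,5-dihydrofuran-2-carboxylate | COC(=O)[C@]1(Cc2ccc(OC(C)(C)C=C)cc2)OC(=O)C(OC(C)=O)=C1c1ccc(OC(C)(C)C=C)c(O[Si](C(C)C)(C(C)C)C(C)C)c1 | intermediate (not isolated)
16 | methyl (2R)-4-hydroxy-2-{4-[(2-methylbut-3-en-2-yl)oxy]benzyl}-3-{4-[(2-methylbut-3-en-2-yl)oxy]-3-[(triisopropylsilyl)oxy]phenyl}-5-oxo-2,5-dihydrofuran-2-carboxylate | COC(=O)[C@]1(Cc2ccc(OC(C)(C)C=C)cc2)OC(=O)C(O)=C1c1ccc(OC(C)(C)C=C)c(O[Si](C(C)C)(C(C)C)C(C)C)c1 | intermediate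
17 | methyl (2R)-4-hydroxy-2-{[3-(3-methylbut-2-en-1-yl)-4-oxocyclohexa-1,5-dien-1-yl]methyl}-3-{3-(3-methylbut-2-en-1-yl)-4-oxo-5-[(triisopropylsilyl)oxy]cyclohexa-1,5-dien-1-yl}-5-oxo-2,5-dihydrofuran-2-carboxylate (new sp3 ring carbons undefined) | COC(=O)[C@]1(CC2=CC(CC=C(C)C)C(=O)C=C2)OC(=O)C(O)=C1C3=CC(CC=C(C)C)C(=O)C(O[Si](C(C)C)(C(C)C)C(C)C)=C3 | intermediate (not isolated)
18 | methyl (2R)-4-hydroxy-2-[4-hydroxy-3-(3-methylbut-2-en-1-yl)benzyl]-3-{4-hydroxy-3-(3-methylbut-2-en-1-yl)-5-[(triisopropylsilyl)oxy]phenyl}-5-oxo-2,5-dihydrofuran-2-carboxylate | COC(=O)[C@]1(Cc2ccc(O)c(CC=C(C)C)c2)OC(=O)C(O)=C1c1cc(O[Si](C(C)C)(C(C)C)C(C)C)c(O)c(CC=C(C)C)c1 | intermediate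
19 | methyl (2R)-3-[3,4-dihydroxy-5-(3-methylbut-2-en-1-yl)phenyl]-4-hydroxy-2-[4-hydroxy-3-(3-methylbut-2-en-1-yl)benzyl]-5-oxo-2,5-dihydrofuran-2-carboxylate | COC(=O)[C@]1(Cc2ccc(O)c(CC=C(C)C)c2)OC(=O)C(O)=C1c1cc(O)c(O)c(CC=C(C)C)c1 | target

**Step count and risks**

Total step count: 11. Longest linear sequence: 9 steps (1, 2, 3, 6, 7, 8, 9, 10, 11, from L-tyrosine).

Most likely to fail, first: step 9. The tertiary α-ketol is very hindered, the aryl ketone is electron-rich, and the acetoxyacetate enolate could instead attack the neighbouring methyl ester in a Dieckmann sense. The fallback sets out from 13 and comes back at 16, and makes the C–C bond before the C–O bond. The lithium enolate of methyl 2-[(tert-butyldimethylsilyl)oxy]acetate (2.5 equiv, THF, −78 → 0 °C) is added to the ketone of 13. The tertiary alkoxide then closes onto the glycolate ester to give the 3-hydroxy-4-silyloxy lactone F1 as a diastereomer mixture. Dehydration of its tertiary benzylic alcohol (Burgess reagent, THF, 50 °C) gives the 4-silyloxy butenolide F2. K2CO3 in MeOH at 0 °C cleaves the labile enol silyl ether but not the aryl triisopropylsilyl ether and gives 16.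

Second: step 10. The acidic enol OH of 16 may promote ionisation of the tertiary allyl ethers (loss of the C5 unit) or cyclisation of the ortho-prenylphenols to chromans at 140 °C. The fallback sets out from 15 and comes back at 18, and rearranges before the enol is unveiled. Enol acetate 15 is isolated from step 9 by leaving out the methanol treatment. It is heated in degassed o-xylene at 140 °C, where no acidic OH is present, to give the bis-prenylated enol acetate F3. DBU (cat.) in MeOH at 0 °C then removes the enol acetate and gives 18.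

Third: step 4. The single etherification may not discriminate well enough between the two catechol oxygens, the branched/linear ratio may be poor, or the free catechol may bind the palladium catalyst. The fallback sets out from 7 and comes back at 8, and builds the tertiary ether by copper-catalysed propargylic substitution followed by semi-hydrogenation. Treating 7 with 3-chloro-3-methylbut-1-yne (1.1 equiv), CuCl2·2H2O (1 mol %) and DBU (1.1 equiv) in MeCN at 0 °C alkylates the more acidic 4-OH and gives the propargyl ether 3-hydroxy-4-[(2-methylbut-3-yn-2-yl)oxy]benzaldehyde F4. H2 (1 atm) over Pd/CaCO3 poisoned with Pb(OAc)2, with quinoline in EtOAc at 23 °C, reduces the alkyne to the alkene and gives 8.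

**Further compounds**

F1 | step 9 | methyl (2R)-4-[(tert-butyldimethylsilyl)oxy]-3-hydroxy-2-{4-[(2-methylbut-3-en-2-yl)oxy]benzyl}-3-{4-[(2-methylbut-3-en-2-yl)oxy]-3-[(triisopropylsilyl)oxy]phenyl}-5-oxotetrahydrofuran-2-carboxylate (mixture at C-3 and C-4) | COC(=O)[C@]1(Cc2ccc(OC(C)(C)C=C)cc2)OC(=O)C(O[Si](C)(C)C(C)(C)C)C1(O)c1ccc(OC(C)(C)C=C)c(O[Si](C(C)C)(C(C)C)C(C)C)c1
F2 | step 9 | methyl (2R)-4-[(tert-butyldimethylsilyl)oxy]-2-{4-[(2-methylbut-3-en-2-yl)oxy]benzyl}-3-{4-[(2-methylbut-3-en-2-yl)oxy]-3-[(triisopropylsilyl)oxy]phenyl}-5-oxo-2,5-dihydrofuran-2-carboxylate | COC(=O)[C@]1(Cc2ccc(OC(C)(C)C=C)cc2)OC(=O)C(O[Si](C)(C)C(C)(C)C)=C1c1ccc(OC(C)(C)C=C)c(O[Si](C(C)C)(C(C)C)C(C)C)c1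
F3 | step 10 | methyl (2R)-4-acetoxy-2-[4-hydroxy-3-(3-methylbut-2-en-1-yl)benzyl]-3-{4-hydroxy-3-(3-methylbut-2-en-1-yl)-5-[(triisopropylsilyl)oxy]phenyl}-5-oxo-2,5-dihydrofuran-2-carboxylate | COC(=O)[C@]1(Cc2ccc(O)c(CC=C(C)C)c2)OC(=O)C(OC(C)=O)=C1c1cc(O[Si](C(C)C)(C(C)C)C(C)C)c(O)c(CC=C(C)C)c1
F4 | step 4 | 3-hydroxy-4-[(2-methylbut-3-yn-2-yl)oxy]benzaldehyde | O=Cc1ccc(OC(C)(C)C#C)c(O)c1
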